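**Retrosynthetic overview**
1. The C2 acetate and the C6 4-methoxybenzoate go on last, which leads back to a C2-silylated 4,6-diol.
2. The C4 tertiary carbinol comes from isopropylcerium addition to a trans-fused bicyclic β-hydroxy ketone.
3. Ring B (seven-membered) is closed by ring-closing metathesis at C8=C9.
4. The key bond C5–C6 comes from an intermolecular aldol between a regiodefined cyclopentanone enolate (ring A fragment) and 3-methylbut-3-enal.
5. Ring A is bought as 2-methylcyclopentane-1,3-dione. It is allylated, desymmetrised with yeast (sets C1 and C2), and its carbonyl is moved from C5 to C4 through a bromohydrin. Ring order: A is present from the start, B is closed in step 10.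

Assumption: daucane numbering is used for positions (C1 quaternary C–CH3, C2 C–OAc, C3 CH2, C4 isopropyl carbinol, C5 ring-fusion CH, C6 C–O-anisoyl, C7 CH2, C8=C9, C10 CH2). The target is 1R,2S,4R,5S,6S in this numbering, which is 1S,3R,3aS,4S,8aR in azulene numbering.

**Step 1**
Reactants: 1 2-methylcyclopentane-1,3-dione; 2 allyl bromide
Product: 3 2-methyl-2-(prop-2-en-1-yl)cyclopentane-1,3-dione
Conditions: NaOH (1 M aq), rt, 48 h
Reagents that add atoms: none
Why: This is an SN2 C-allylation of a stabilised 1,3-diketone enolate in water, where the fully ionised enolate reacts at carbon and builds the still prochiral quaternary carbon C1.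

**Step 2**
Reactants: 3 2-methyl-2-(prop-2-en-1-yl)cyclopentane-1,3-dione
Product: 4 (2S,3S)-3-hydroxy-2-methyl-2-(prop-2-en-1-yl)cyclopentan-1-one (OH cis to allyl)
Conditions: baker's yeast, D-glucose, H2O, 30 °C, 48 h; chromatography
Reagents that add atoms: none
Why: In this enzymatic desymmetrising ketone reduction the yeast reductases reduce only one of the two enantiotopic carbonyl groups and deliver hydride from the methyl-bearing face, which sets C2 as S (OH cis to allyl) and thereby fixes the quaternary centre C1, with the minor 2R,3S isomer removed by chromatography.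

**Step 3**
Reactants: 4 (2S,3S)-3-hydroxy-2-methyl-2-(prop-2-en-1-yl)cyclopentan-1-one
Product: 5 (2S,3S)-3-[(tert-butyldimethylsilyl)oxy]-2-methyl-2-(prop-2-en-1-yl)cyclopentan-1-one
Conditions: TBSCl, imidazole, DMF, 40 °C
Reagents that add atoms: tert-butyldimethylsilyl chloride (TBSCl), CC(C)(C)[Si](C)(C)Cl
Why: Silyl ether protection masks the C2 hydroxyl with a group that survives strong base, SmI2, the ruthenium carbene and the organocerium reagent and later shields one ring face, and no stereocentre is touched.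

**Step 4**
Reactants: 5 (2S,3S)-3-[(tert-butyldimethylsilyl)oxy]-2-methyl-2-(prop-2-en-1-yl)cyclopentan-1-one
Product: 7 (4S,5S)-4-[(tert-butyldimethylsilyl)oxy]-5-methyl-5-(prop-2-en-1-yl)cyclopent-1-en-1-yl trifluoromethanesulfonate, via potassium enolate 6 (not isolated)
Conditions: KN(SiMe3)2, THF, −78 °C; then PhNTf2, −78 to 0 °C
Reagents that add atoms: N-phenylbis(trifluoromethanesulfonimide) (PhNTf2), O=S(=O)(N(c1ccccc1)S(=O)(=O)C(F)(F)F)C(F)(F)F
Why: In this enolate O-triflation only C4 carries α-hydrogens because C1 is quaternary, so a single enol triflate forms, as it does with hindered 17-keto steroids.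

**Step 5**
Reactants: 7 (4S,5S)-4-[(tert-butyldimethylsilyl)oxy]-5-methyl-5-(prop-2-en-1-yl)cyclopent-1-en-1-yl trifluoromethanesulfonate
Product: 8 tert-butyldimethyl{[(1S,2R)-2-methyl-2-(prop-2-en-1-yl)cyclopent-3-en-1-yl]oxy}silane
Conditions: Pd(OAc)2 (5 mol %), PPh3, HCO2H, Bu3N, DMF, 60 °C
Reagents that add atoms: none
Why: Palladium-catalysed formate hydrogenolysis of the vinyl triflate (oxidative addition to zerovalent palladium, decarboxylation of formate, reductive elimination) replaces OTf by H and leaves the isolated allyl group and both stereocentres alone.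

**Step 6**
Reactants: 8 tert-butyldimethyl{[(1S,2R)-2-methyl-2-(prop-2-en-1-yl)cyclopent-3-en-1-yl]oxy}silane
Product: 9 (1R,2R,3S,4S)-2-bromo-4-[(tert-butyldimethylsilyl)oxy]-3-methyl-3-(prop-2-en-1-yl)cyclopentan-1-ol
Conditions: NBS (1.05 equiv), acetone–H2O 4:1, 0 °C, dark
Reagents that add atoms: N-bromosuccinimide (NBS), O=C1CCC(=O)N1Br; water, O
Why: In this electrophilic bromohydrin formation the cis-disubstituted ring olefin is much more nucleophilic than the monosubstituted allyl group, and water opens the bromonium ion anti at C4 because C5 is neopentyl, so O ends on C4 and Br on C5, and either trans-bromohydrin is usable because both new centres lose their configuration in steps 7 and 9.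

**Step 7**
Reactants: 9 (1R,2R,3S,4S)-2-bromo-4-[(tert-butyldimethylsilyl)oxy]-3-methyl-3-(prop-2-en-1-yl)cyclopentan-1-ol
Product: 10 (2R,3S,4S)-2-bromo-4-[(tert-butyldimethylsilyl)oxy]-3-methyl-3-(prop-2-en-1-yl)cyclopentan-1-one
Conditions: Dess–Martin periodinane, CH2Cl2, 0 °C to rt
Reagents that add atoms: none
Why: Dess–Martin oxidation is neutral, so the secondary carbinol becomes the C4 ketone without loss of HBr (C1 has no hydrogen) or of the β-silyloxy group, which completes the shift of the carbonyl from C5 to C4.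

**Step 8**
Reactants: 11 3-methylbut-3-en-1-ol
Product: 12 3-methylbut-3-enal
Conditions: Dess–Martin periodinane, NaHCO3, CH2Cl2, 0 °C; filtered and used at once as a cold solution
Reagents that add atoms: none
Why: Buffered Dess–Martin oxidation gives the β,γ-unsaturated aldehyde without the acid or base that would move the double bond into conjugation.

**Step 9 (key step)**
Reactants: 10 (2R,3S,4S)-2-bromo-4-[(tert-butyldimethylsilyl)oxy]-3-methyl-3-(prop-2-en-1-yl)cyclopentan-1-one; 12 3-methylbut-3-enal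
Product: 14 (2S,3R,4S)-4-[(tert-butyldimethylsilyl)oxy]-2-[(1S)-1-hydroxy-3-methylbut-3-en-1-yl]-3-methyl-3-(prop-2-en-1-yl)cyclopentan-1-one, via samarium enolate 13 (not isolated)
Conditions: SmI2 (2.1 equiv), THF, −78 °C, 10 min; then 12 (1.3 equiv), −78 °C; pH 7 buffer at −78 °C
Reagents that add atoms: none
Why: In this samarium Reformatsky-type intermolecular aldol, two-electron cleavage of the C5–Br bond gives the weakly basic enolate only across C4–C5 (no C3 enolate, so no loss of OTBS and no enolisation of 12), the aldehyde reacts in a closed Zimmerman–Traxler chair on the face opposite the allyl and OTBS groups (sets 5S), and the ring-locked E enolate gives the anti aldol (sets 6S).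

**Step 10**
Reactants: 14 (2S,3R,4S)-4-[(tert-butyldimethylsilyl)oxy]-2-[(1S)-1-hydroxy-3-methylbut-3-en-1-yl]-3-methyl-3-(prop-2-en-1-yl)cyclopentan-1-one
Product: 15 (3S,3aR,8S,8aS)-3-[(tert-butyldimethylsilyl)oxy]-8-hydroxy-3a,6-dimethyl-3,3a,4,7,8,8a-hexahydroazulen-1(2H)-one
Conditions: RuCl2(=CHPh)(PCy3)(H2IMes) (second-generation Grubbs catalyst, 5 mol %), CH2Cl2 (2 mM), 40 °C
Reagents that add atoms: none
Why: In this ring-closing olefin metathesis the catalyst loads on the allyl terminus and closes onto the 1,1-disubstituted olefin with loss of ethene, which forms ring B as the trans-fused cycloheptene with the trisubstituted C8=C9 bond in place, under neutral conditions that do not epimerise C5.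

**Step 11**
Reactants: 15 (3S,3aR,8S,8aS)-3-[(tert-butyldimethylsilyl)oxy]-8-hydroxy-3a,6-dimethyl-3,3a,4,7,8,8a-hexahydroazulen-1(2H)-one; 16 isopropylmagnesium chloride
Product: 17 (1S,3R,3aS,4S,8aR)-1-[(tert-butyldimethylsilyl)oxy]-6,8a-dimethyl-3-(propan-2-yl)-1,2,3,3a,4,5,8,8a-octahydroazulene-3,4-diol
Conditions: CeCl3 (anhydrous, 4 equiv), 16 (4 equiv), THF, −78 °C, 1 h; then 15, −78 °C; aqueous work-up
Reagents that add atoms: none
Why: In this organocerium 1,2-addition the weakly basic reagent adds rather than enolising or reducing the hindered β-oxygenated ketone, and because the C6 alkoxide ties the metal to the ketone oxygen the isopropyl group enters from the face that carries H5, opposite C1 and its angular methyl, which gives the 4R carbinol (OH cis to the methyl) and locks C5.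

**Step 12**
Reactants: 17 (1S,3R,3aS,4S,8aR)-1-[(tert-butyldimethylsilyl)oxy]-6,8a-dimethyl-3-(propan-2-yl)-1,2,3,3a,4,5,8,8a-octahydroazulene-3,4-diol; 18 4-methoxybenzoyl chloride
Product: 19 (1S,3R,3aS,4S,8aR)-1-[(tert-butyldimethylsilyl)oxy]-3-hydroxy-6,8a-dimethyl-3-(propan-2-yl)-1,2,3,3a,4,5,8,8a-octahydroazulen-4-yl 4-methoxybenzoate
Conditions: Et3N, DMAP (cat.), CH2Cl2, 40 °C
Reagents that add atoms: none
Why: DMAP-catalysed acylation reaches only the secondary C6 hydroxyl, because the C4 hydroxyl is tertiary and flanked by isopropyl and C2 is still silylated, and the C–O bond at C6 is not touched.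

**Step 13**
Reactants: 19 (1S,3R,3aS,4S,8aR)-1-[(tert-butyldimethylsilyl)oxy]-3-hydroxy-6,8a-dimethyl-3-(propan-2-yl)-1,2,3,3a,4,5,8,8a-octahydroazulen-4-yl 4-methoxybenzoate
Product: 20 (1S,3R,3aS,4S,8aR)-1,3-dihydroxy-6,8a-dimethyl-3-(propan-2-yl)-1,2,3,3a,4,5,8,8a-octahydroazulen-4-yl 4-methoxybenzoate
Conditions: HF·pyridine, THF, 0 °C to rt
Reagents that add atoms: none
Why: Fluoride-driven desilylation under non-basic conditions frees the hindered C2 hydroxyl without ester hydrolysis or acyl migration and without ionising the tertiary carbinol.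

**Step 14**
Reactants: 20 (1S,3R,3aS,4S,8aR)-1,3-dihydroxy-6,8a-dimethyl-3-(propan-2-yl)-1,2,3,3a,4,5,8,8a-octahydroazulen-4-yl 4-methoxybenzoate; 21 acetic anhydride
Product: 22 (1S,3R,3aS,4S,8aR)-1-acetoxy-3-hydroxy-6,8a-dimethyl-3-(propan-2-yl)-1,2,3,3a,4,5,8,8a-octahydroazulen-4-yl 4-methoxybenzoate (target)
Conditions: pyridine, DMAP (cat.), CH2Cl2, rt
Reagents that add atoms: none
Why: DMAP-catalysed acetylation takes the only remaining secondary hydroxyl (C2) with retention, while the hindered tertiary C4 hydroxyl stays free at room temperature.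

**Compound list**
1 | 2-methylcyclopentane-1,3-dione | CC1C(=O)CCC1=O | starting material
2 | allyl bromide | C=CCBr | starting material
3 | 2-methyl-2-(prop-2-en-1-yl)cyclopentane-1,3-dione | C=CCC1(C)C(=O)CCC1=O | intermediate
4 | (2S,3S)-3-hydroxy-2-methyl-2-(prop-2-en-1-yl)cyclopentan-1-one | C=CC[C@@]1(C)[C@@H](O)CCC1=O | intermediate
5 | (2S,3S)-3-[(tert-butyldimethylsilyl)oxy]-2-methyl-2-(prop-2-en-1-yl)cyclopentan-1-one | C=CC[C@@]1(C)[C@@H](O[Si](C)(C)C(C)(C)C)CCC1=O | intermediate
6 | potassium (4S,5S)-4-[(tert-butyldimethylsilyl)oxy]-5-methyl-5-(prop-2-en-1-yl)cyclopent-1-en-1-olate (not isolated) | [K+].C=CC[C@@]1(C)[C@@H](O[Si](C)(C)C(C)(C)C)CC=C1[O-] | intermediate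
7 | (4S,5S)-4-[(tert-butyldimethylsilyl)oxy]-5-methyl-5-(prop-2-en-1-yl)cyclopent-1-en-1-yl trifluoromethanesulfonate | C=CC[C@@]1(C)[C@@H](O[Si](C)(C)C(C)(C)C)CC=C1OS(=O)(=O)C(F)(F)F | intermediate
8 | tert-butyldimethyl{[(1S,2R)-2-methyl-2-(prop-2-en-1-yl)cyclopent-3-en-1-yl]oxy}silane | C=CC[C@@]1(C)[C@@H](O[Si](C)(C)C(C)(C)C)CC=C1 | intermediate
9 | (1R,2R,3S,4S)-2-bromo-4-[(tert-butyldimethylsilyl)oxy]-3-methyl-3-(prop-2-en-1-yl)cyclopentan-1-ol | C=CC[C@@]1(C)[C@@H](O[Si](C)(C)C(C)(C)C)C[C@@H](O)[C@@H]1Br | intermediate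
10 | (2R,3S,4S)-2-bromo-4-[(tert-butyldimethylsilyl)oxy]-3-methyl-3-(prop-2-en-1-yl)cyclopentan-1-one | C=CC[C@@]1(C)[C@@H](O[Si](C)(C)C(C)(C)C)CC(=O)[C@@H]1Br | intermediate
11 | 3-methylbut-3-en-1-ol | C=C(C)CCO | starting material
12 | 3-methylbut-3-enal | C=C(C)CC=O | intermediate
13 | diiodosamarium (3R,4S)-4-[(tert-butyldimethylsilyl)oxy]-3-methyl-3-(prop-2-en-1-yl)cyclopent-1-en-1-olate (not isolated) | C=CC[C@@]1(C)[C@@H](O[Si](C)(C)C(C)(C)C)CC(O[Sm](I)I)=C1 | intermediate
14 | (2S,3R,4S)-4-[(tert-butyldimethylsilyl)oxy]-2-[(1S)-1-hydroxy-3-methylbut-3-en-1-yl]-3-methyl-3-(prop-2-en-1-yl)cyclopentan-1-one | C=CC[C@@]1(C)[C@@H](O[Si](C)(C)C(C)(C)C)CC(=O)[C@@H]1[C@@H](O)CC(C)=C | intermediate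
15 | (3S,3aR,8S,8aS)-3-[(tert-butyldimethylsilyl)oxy]-8-hydroxy-3a,6-dimethyl-3,3a,4,7,8,8a-hexahydroazulen-1(2H)-one | O[C@H]2CC(C)=CC[C@@]3(C)[C@@H](O[Si](C)(C)C(C)(C)C)CC(=O)[C@H]23 | intermediate
16 | isopropylmagnesium chloride | CC(C)[Mg]Cl | starting material
17 | (1S,3R,3aS,4S,8aR)-1-[(tert-butyldimethylsilyl)oxy]-6,8a-dimethyl-3-(propan-2-yl)-1,2,3,3a,4,5,8,8a-octahydroazulene-3,4-diol | O[C@H]2CC(C)=CC[C@@]3(C)[C@@H](O[Si](C)(C)C(C)(C)C)C[C@@](O)(C(C)C)[C@H]23 | intermediate
18 | 4-methoxybenzoyl chloride | COc1ccc(C(=O)Cl)cc1 | starting material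
19 | (1S,3R,3aS,4S,8aR)-1-[(tert-butyldimethylsilyl)oxy]-3-hydroxy-6,8a-dimethyl-3-(propan-2-yl)-1,2,3,3a,4,5,8,8a-octahydroazulen-4-yl 4-methoxybenzoate | COc1ccc(C(=O)O[C@H]2CC(C)=CC[C@@]3(C)[C@@H](O[Si](C)(C)C(C)(C)C)C[C@@](O)(C(C)C)[C@H]23)cc1 | intermediate
20 | (1S,3R,3aS,4S,8aR)-1,3-dihydroxy-6,8a-dimethyl-3-(propan-2-yl)-1,2,3,3a,4,5,8,8a-octahydroazulen-4-yl 4-methoxybenzoate | COc1ccc(C(=O)O[C@H]2CC(C)=CC[C@@]3(C)[C@@H](O)C[C@@](O)(C(C)C)[C@H]23)cc1 | intermediate
21 | acetic anhydride | CC(=O)OC(C)=O | starting material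
22 | (1S,3R,3aS,4S,8aR)-1-acetoxy-3-hydroxy-6,8a-dimethyl-3-(propan-2-yl)-1,2,3,3a,4,5,8,8a-octahydroazulen-4-yl 4-methoxybenzoate | COc1ccc(C(=O)O[C@H]2CC(C)=CC[C@@]3(C)[C@@H](OC(C)=O)C[C@@](O)(C(C)C)[C@H]23)cc1 | target

**Total step count:** 14.
**Longest linear sequence:** 13 (steps 1–7 and 9–14). Step 8 is a one-step side branch.

**Three steps most likely to fail**

Step 9. The enolate carbon sits next to a quaternary centre, so the anti/syn ratio at C6 may be modest, and 12 is fragile. The fallback stops relying on the aldol for C6 and sets this centre by a hydroxyl-directed reduction. It sets out from 10 and comes back at 17. The aldol is run as before. The syn aldol F5 (C6 epimer of 14) is kept and taken through the same metathesis to the C6-epimeric bicyclic hydroxy ketone F6, then through the same organocerium addition to the C6-epimeric diol F7. Dess–Martin oxidation of F7, alone or mixed with 17, gives the single β-hydroxy ketone F8. Me4NBH(OAc)3 in MeCN–AcOH at −20 °C then binds to the tertiary C4 hydroxyl and delivers hydride to the same face of the C6 carbonyl (Evans–Saksena 1,3-anti reduction). This returns 17 with the 6S carbinol.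

Step 11. The hindered ketone may be reduced or enolised by a β-hydride-bearing secondary nucleophile, or may react slowly. The fallback brings in the three carbons as a smaller sp2 nucleophile without β-hydrogens and saturates afterwards. It sets out from 15 and comes back at 17. Isopropenylmagnesium bromide with CeCl3 in THF at −78 °C adds from the same H5 face and gives the isopropenyl carbinol F9. RhCl(PPh3)3 under H2 (1 atm, benzene–EtOH) then hydrogenates only the 1,1-disubstituted olefin and leaves the trisubstituted C8=C9 bond, which gives 17.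

Step 6. NBS may also attack the allyl group, or the bromonium ion may open at the wrong carbon. The fallback drops the alkene chemistry and moves the carbonyl through an acyloin. It sets out from the potassium enolate 6 (made from 5 as in step 4) and comes back at the samarium enolate 13.
- Oxidation of 6 with 2-(phenylsulfonyl)-3-phenyloxaziridine at −78 °C gives the α-hydroxy ketone F1.
- NaBH4 in MeOH reduces the C5 ketone to the diol F2.
- TEMPO with PhI(OAc)2 oxidises only the unhindered C4 carbinol, since the C5 carbinol is neopentyl, and gives the transposed α-hydroxy ketone F3.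
- Ac2O, pyridine and DMAP give the α-acetoxy ketone F4.
- SmI2 (2.1 equiv, THF, −78 °C) cleaves the C5–OAc bond of F4 and forms 13, which is treated with 12 as in step 9.

**Further compounds**
F1 | step 6 | (2S,3S,5S)-3-[(tert-butyldimethylsilyl)oxy]-5-hydroxy-2-methyl-2-(prop-2-en-1-yl)cyclopentan-1-one | C=CC[C@@]1(C)[C@@H](O[Si](C)(C)C(C)(C)C)C[C@H](O)C1=O
F2 | step 6 | (1S,2S,3R,4S)-4-[(tert-butyldimethylsilyl)oxy]-3-methyl-3-(prop-2-en-1-yl)cyclopentane-1,2-diol | C=CC[C@@]1(C)[C@@H](O[Si](C)(C)C(C)(C)C)C[C@H](O)[C@H]1O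
F3 | step 6 | (2S,3R,4S)-4-[(tert-butyldimethylsilyl)oxy]-2-hydroxy-3-methyl-3-(prop-2-en-1-yl)cyclopentan-1-one | C=CC[C@@]1(C)[C@@H](O[Si](C)(C)C(C)(C)C)CC(=O)[C@H]1O
F4 | step 6 | (1S,2R,3S)-3-[(tert-butyldimethylsilyl)oxy]-2-methyl-5-oxo-2-(prop-2-en-1-yl)cyclopentyl acetate | C=CC[C@@]1(C)[C@@H](O[Si](C)(C)C(C)(C)C)CC(=O)[C@H]1OC(C)=O
F5 | step 9 | (2S,3R,4S)-4-[(tert-butyldimethylsilyl)oxy]-2-[(1R)-1-hydroxy-3-methylbut-3-en-1-yl]-3-methyl-3-(prop-2-en-1-yl)cyclopentan-1-one | C=CC[C@@]1(C)[C@@H](O[Si](C)(C)C(C)(C)C)CC(=O)[C@@H]1[C@H](O)CC(C)=C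
F6 | step 9 | (3S,3aR,8R,8aS)-3-[(tert-butyldimethylsilyl)oxy]-8-hydroxy-3a,6-dimethyl-3,3a,4,7,8,8a-hexahydroazulen-1(2H)-one | O[C@@H]2CC(C)=CC[C@@]3(C)[C@@H](O[Si](C)(C)C(C)(C)C)CC(=O)[C@H]23
F7 | step 9 | (1S,3R,3aS,4R,8aR)-1-[(tert-butyldimethylsilyl)oxy]-6,8a-dimethyl-3-(propan-2-yl)-1,2,3,3a,4,5,8,8a-octahydroazulene-3,4-diol | O[C@@H]2CC(C)=CC[C@@]3(C)[C@@H](O[Si](C)(C)C(C)(C)C)C[C@@](O)(C(C)C)[C@H]23
F8 | step 9 | (1S,3R,3aR,8aR)-1-[(tert-butyldimethylsilyl)oxy]-3-hydroxy-6,8a-dimethyl-3-(propan-2-yl)-2,3,3a,5,8,8a-hexahydroazulen-4(1H)-one | O=C2CC(C)=CC[C@@]3(C)[C@@H](O[Si](C)(C)C(C)(C)C)C[C@@](O)(C(C)C)[C@H]23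
F9 | step 11 | (1S,3S,3aS,4S,8aR)-1-[(tert-butyldimethylsilyl)oxy]-6,8a-dimethyl-3-(prop-1-en-2-yl)-1,2,3,3a,4,5,8,8a-octahydroazulene-3,4-diol | O[C@H]2CC(C)=CC[C@@]3(C)[C@@H](O[Si](C)(C)C(C)(C)C)C[C@@](O)(C(C)=C)[C@H]23
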